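## Analysis of the target

Renealtin A is a diarylheptanoid whose seven-carbon chain is closed to a 2,3,5-trisubstituted oxolane. With the ring numbered O1, C2, C3, C4, C5, C2 carries a 4-hydroxy-3-methoxybenzyl group, C3 a free hydroxyl, and C5 a CH2 group (C6) that leads to an aryl ketone (C7) on a second guaiacyl ring. The three stereocentres are (2R,3R,5R) and put all three substituents on one face of the ring: 2,3-cis, 2,5-cis and therefore 3,5-cis. The sensitive groups are the two electron-rich phenols, which tolerate neither organolithium bases nor peroxidic oxidants unprotected, and the β-alkoxy ketone O1–C5–C6–C7(=O), which can open by retro-oxa-Michael reaction under base and so epimerise C5. The difficulty is the contra-steric all-cis pattern: the 2,3-cis pair sits next to the ring oxygen, and the 1,3-relation of C3 to C5 must be controlled across a CH2 group. In addition the two nearly identical aryl ends differ in oxidation level (benzylic CH2 against C=O) and must be introduced by different chemistry. The strategy rests on the O1–C2 bond: once it is cut, the C5 oxygen is a hydroxyl that is homoallylic to a C2=C3 alkene in the open chain. That hydroxyl can first guide an oxygen atom onto the alkene (the future C3 hydroxyl) and then attack C2 of the epoxide, so one group serves as director and as ring-closing nucleophile.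

## Retrosynthetic reasoning

**18 from 17.** Only the two phenolic O–Si bonds are cut: target 18 is taken back to its bis-silyl ether 17. Free guaiacol rings would be deprotonated by the organolithium reagents used earlier and oxidised in the key step, so they stay capped to the end. The forward reaction must remove silicon without letting base reach the β-alkoxy ketone.

**17 from 15 through 16.** The O1–C2 bond is cut, which turns C2–C3 into the cis-epoxide of 16 and, one stage further back, into the Z-alkene of 15.
- Why here: C2 is the only ring carbon where the C–O bond can form by an SN2 opening whose leaving oxygen becomes the C3 hydroxyl. Cutting O1–C5 instead would need a leaving group β to an enolisable ketone and would remove the hydroxyl that steers the oxidant.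
- What is gained: the ring and both C2 and C3 arise from an acyclic compound with one stereocentre. The Z geometry becomes the 2,3-cis relation, and one face selection gives the 3,5-relation.
- What the forward reaction must achieve: 17 requires the (2S,3R)-epoxide 16, in which the epoxide oxygen is anti to the C5 hydroxyl when the chain C6–C5–C4–C3–C2 is drawn extended. In the chair through which a vanadium-bound homoallylic alkoxide passes oxygen to its alkene, the Z substituent keeps the far alkene carbon outside the chair. An equatorial C5 side chain then leads to the syn epoxy alcohol, which is the wrong face. The hydroxyl alone therefore cannot be relied on to choose the face. A chiral ligand on vanadium must override the substrate's preference, and this is where the risk of the route lies.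

**15 from 14.** The Z-alkene is taken back to the alkyne of 14. The geometry must be pure because it is transcribed into the 2,3-cis relation, and syn semihydrogenation of an alkyne is the most dependable source of a Z-alkene. The alkyne also allows the carbon chain to be joined by acetylide chemistry.

**14 from 13.** The C7 ketone is taken back to the 1,3-dithiane of 13, so that C7 can act as an acyl anion when the chain is built. Sulfur must be removed before palladium is used in the semihydrogenation and before the peroxide of the key step, which would oxidise it.

**13 from 7 and 11 (as its acetylide 12).** The C3–C4 bond is cut between the alkyne and the terminal carbon of epoxide 7. This joins the two aryl halves in one convergent step, at a carbon remote from the stereocentre, and leaves the C5 hydroxyl free where it is needed.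

**7 from 3 (as its anion 5) and 4 (through 6).** The C6–C7 bond is cut. The lithiated dithiane 5 opens (S)-epichlorohydrin 4 at the epoxide CH2, and the chloroalkoxide 6 closes to the new epoxide 7. The only stereocentre brought into the key step is thus purchased. Because the dithiane is attached first and the alkyne second, it is the (S)-enantiomer 4 that maps onto (R) at C5.

**11 from 9 and 10; 9 from 8; 8 and 3 from 2; 2 from 1.** The benzylic–alkyne bond of 11 is cut to benzylic bromide 9 and ethynylmagnesium bromide 10. Bromide 9 comes from alcohol 8 and aldehyde 2, and dithiane 3 comes from the same aldehyde 2. Both aryl groups therefore derive from vanillin 1 through one common silylated intermediate.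

## Alternatives that were turned down

**Alternative 1:** The oxolane with its two exocyclic CH2 groups is traced to a [4+3] cycloadduct of furan A1 and 1,1,3,3-tetrabromoacetone A2. A1 supplies O1 and C2–C5; A2 supplies the two CH2 groups joined through a carbonyl that must later be cleaved.
- Forward key step: Zn/Cu couple A3 reduces A2 to an oxyallyl cation, which adds across the 2- and 5-positions of A1. The remaining bromines are removed by zinc in the same operation, giving meso-8-oxabicyclo[3.2.1]oct-6-en-3-one A4.
- In its favour: two cheap components, one operation, and a 2,5-cis relation locked by the bicycle. On that relation it is more secure than the chosen route.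
- Against it for this target:
  - A4 is achiral and must be desymmetrised.
  - The C3 hydroxyl must come from the ring alkene by hydroboration, which attacks from the side of the oxygen bridge and so places the hydroxyl trans to both CH2 arms; an inversion is then needed.
  - The carbonyl bridge must be cut between two nearly equivalent CH2 groups (a Baeyer–Villiger step steered only by the remote hydroxyl).
  - Neither aryl group is present. One arm needs an sp3–sp2 coupling next to a β-oxygen, the other an aryl ketone synthesis.
- Comparison: more than a dozen operations after the cycloaddition, against eleven in total for the chosen route. The chosen route carries both aryl groups from the start and obtains the 2,3-cis pair directly from alkene geometry.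

**Alternative 2:** The C4–C5 bond is cut. The ring is traced to the cis-2,5-disubstituted 4-methylidene-1,3-dioxolane A5, an enol acetal built from a 2-hydroxy acid component (C2 with its arylmethyl group) and an aldehyde component (C5, C6 and the masked ketone).
- Forward key step: iBu3Al A6 ionises the acetal C–O bond on the enol ether side to an aluminium enolate and an oxocarbenium ion. The enolate carbon attacks the oxocarbenium carbon (Petasis–Ferrier rearrangement), and the resulting oxolan-3-one is reduced by the same reagent to the all-cis alcohol A7.
- In its favour: C2 comes from a stereodefined hydroxy acid, the closure places the C5 substituent cis to it, and hydride then arrives on the face away from both substituents. Substrate control thus works in one direction for all three centres. On the 2,5- and 3,5-relations this is stronger than the chosen route, in which the ligand must override the substrate.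
- Against it:
  - The enantiopure hydroxy acid with the protected guaiacyl ring needs its own asymmetric synthesis, and the aldehyde partner must also be made.
  - The dioxolanone must be formed cis and then methylenated with a titanium alkylidene reagent in the presence of a thioacetal.
  - A5 is an acid-labile enol acetal.
  - At the oxolanone stage C2 is α to a ketone and can epimerise.
- Comparison: counting both components the sequence is longer, and it ends with the same thioacetal hydrolysis and desilylation. In exchange, the chosen strategy offers a precursor made entirely by anion–epoxide unions from one purchased stereocentre, and a catalytic, stereospecific ring closure.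

**Alternative 3:** Two bonds at C2 are cut: O1–C2 and the bond from C2 to the benzylic CH2. The precursor is diazoketone A8, whose C5 oxygen carries the 4-silyloxy-3-methoxybenzyl group as an ether and whose C7 ketone is a dioxolane.
- Forward key step: Cu(hfacac)2 A9 converts the diazo carbon into a carbenoid. The ether oxygen adds to it to give a five-membered oxonium ylide (O1–C2 bond and ring), and the benzyl group moves from oxygen to carbon in a [1,2]-Stevens shift to give the cis-oxolan-3-one A10. Hydride reduction from the face away from the two substituents would then give the all-cis alcohol.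
- In its favour: ring, C2 stereocentre and a C–C bond in one step from a precursor with one easily made stereocentre. As in alternative 2, the reduction has a facial bias that points the right way, which makes it stronger than the chosen route on the 3,5-relation.
- Against it:
  - The [1,2]-shift runs through a radical pair, so homodimerisation, C–H insertion and incomplete cis selectivity at C2 compete in the very step that carries the strategy.
  - The diazoketone needs a diazoalkane acylation of a β-alkoxy acid derivative that can eliminate.
  - The C7 ketone needs a ketal put on and taken off.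
  - C2 of A10 is epimerisable.
- Comparison: the step count would be similar, but with a hazardous reagent class and a radical recombination where the chosen route has an ionic SN2 closure whose stereochemical outcome is fixed by alkene geometry.

Key step: step 10

Abbreviations: Ar = 4-[(tert-butyldimethylsilyl)oxy]-3-methoxyphenyl; TBS = tert-butyldimethylsilyl; (R,R)-BHA = (1R,2R)-N,N'-dihydroxy-N,N'-bis(diphenylacetyl)cyclohexane-1,2-diamine. Ring numbering is O1, C2 (arylmethyl), C3 (OH), C4, C5, with C6 and C7 (C=O) in the side chain.

Assumption: (R,R)-BHA is taken to be the ligand enantiomer that transfers oxygen to the alkene face leading to epoxide 16; if its sense is the opposite, the (S,S)-ligand is used and nothing else changes.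

## Route

Step 1
Reactants: 1 vanillin (4-hydroxy-3-methoxybenzaldehyde)
Product: 2 4-[(tert-butyldimethylsilyl)oxy]-3-methoxybenzaldehyde (ArCHO)
Conditions: TBSCl, imidazole, DMF, rt
Reagents that add atoms: tert-butyldimethylsilyl chloride, CC(C)(C)[Si](C)(C)Cl
Why: Imidazole-promoted silylation of the phenol; the aldehyde is untouched, and the aryl silyl ether withstands the organolithium, Lewis-acid and oxidative steps that follow while leaving under buffered fluoride at the end.

Step 2
Reactants: 2 ArCHO
Product: 3 2-Ar-1,3-dithiane
Conditions: HS(CH2)3SH, BF3·OEt2 (cat.), CH2Cl2, 0 °C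
Reagents that add atoms: propane-1,3-dithiol, SCCCS
Why: Lewis-acid-catalysed dithioacetalisation of an aromatic aldehyde, the first half of a Corey–Seebach umpolung; the aryl silyl ether tolerates brief exposure to catalytic BF3·OEt2 at 0 °C.

Step 3
Reactants: 3 2-Ar-1,3-dithiane; 4 (S)-epichlorohydrin [(2S)-2-(chloromethyl)oxirane]
Product: 7 (S)-2-Ar-2-(oxiran-2-ylmethyl)-1,3-dithiane, via 2-lithio-2-Ar-1,3-dithiane 5 (not isolated), via lithium chloroalkoxide 6 (not isolated)
Conditions: n-BuLi, THF, −78 to −25 °C; then 4, −78 °C to rt
Reagents that add atoms: none
Why: Corey–Seebach alkylation: the lithiated dithiane opens the epoxide of 4 at its CH2 carbon, and on warming the alkoxide displaces chloride to form the new epoxide. No bond at the stereocentre is touched, so the configuration of 4 is carried over and becomes C5 of the target; attack at the epoxide rather than at C–Cl is what leads to the (S)-epoxide.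

Step 4
Reactants: 2 ArCHO
Product: 8 ArCH2OH, {4-[(tert-butyldimethylsilyl)oxy]-3-methoxyphenyl}methanol
Conditions: NaBH4, MeOH/THF, 0 °C
Reagents that add atoms: none
Why: Borohydride reduction of an aromatic aldehyde; a short reaction at 0 °C keeps the aryl silyl ether intact.

Step 5
Reactants: 8 ArCH2OH
Product: 9 ArCH2Br, [4-(bromomethyl)-2-methoxyphenoxy](tert-butyl)dimethylsilane
Conditions: CBr4, PPh3, CH2Cl2, 0 °C
Reagents that add atoms: carbon tetrabromide, BrC(Br)(Br)Br
Why: Appel bromination of a benzylic alcohol under neutral conditions, which spares the silyl ether; the easily ionised bromide is used without storage.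

Step 6
Reactants: 9 ArCH2Br; 10 ethynylmagnesium bromide
Product: 11 3-Ar-prop-1-yne (ArCH2C≡CH)
Conditions: CuBr·SMe2 (10 mol %), THF, 0 °C to rt
Reagents that add atoms: none
Why: Copper-catalysed sp3–sp coupling of a benzylic bromide with an alkynyl Grignard reagent; an excess of 10 keeps the product from being metallated and benzylated a second time.

Step 7
Reactants: 11 3-Ar-prop-1-yne; 7 (S)-2-Ar-2-(oxiran-2-ylmethyl)-1,3-dithiane
Product: 13 (2R)-1-(2-Ar-1,3-dithian-2-yl)-6-Ar-hex-4-yn-2-ol, via lithium acetylide 12 (not isolated)
Conditions: n-BuLi, THF, −78 °C; BF3·OEt2; then 7, −78 °C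
Reagents that add atoms: none
Why: Yamaguchi–Hirao alkynylation: the alkynyl trifluoroborate formed from 12 and BF3·OEt2 opens the monosubstituted epoxide at its terminal carbon and forms the C3–C4 bond without touching the stereocentre. The low temperature and the weakly basic borate keep the benzylic–propargylic CH2 from isomerising to the allene.

Step 8
Reactants: 13 (2R)-1-(2-Ar-1,3-dithian-2-yl)-6-Ar-hex-4-yn-2-ol
Product: 14 (3R)-1,7-di-Ar-3-hydroxyhept-5-yn-1-one
Conditions: MeI, CaCO3, MeCN/H2O (9:1), 45 °C
Reagents that add atoms: water, O
Why: Alkylative thioacetal hydrolysis: S-methylation, then water adds to the thionium ion stabilised by the electron-rich arene. The buffered, near-neutral medium spares the β-hydroxy ketone from dehydration, and sulfur is removed before palladium and peroxide are used.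

Step 9
Reactants: 14 (3R)-1,7-di-Ar-3-hydroxyhept-5-yn-1-one
Product: 15 (3R,5Z)-1,7-di-Ar-3-hydroxyhept-5-en-1-one
Conditions: H2 (1 atm), Pd/CaCO3 poisoned with Pb(OAc)2 (Lindlar catalyst), quinoline, EtOAc, rt
Reagents that add atoms: none
Why: Lindlar semihydrogenation: syn addition of H2 on the poisoned palladium surface gives the Z-alkene, and the aryl ketone and silyl ethers are inert; uptake is stopped at one equivalent.

Step 10
Reactants: 15 (3R,5Z)-1,7-di-Ar-3-hydroxyhept-5-en-1-one
Product: 17 (2R,3R,5R)-2-(ArCH2)-5-(2-Ar-2-oxoethyl)oxolan-3-ol (bis-TBS ether of renealtin A), via cis-epoxy alcohol 16 (not isolated)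
Conditions: VO(OiPr)3 (5 mol %), (R,R)-BHA (10 mol %), TBHP (in decane), toluene, 0 °C to rt; then CSA (10 mol %), rt
Reagents that add atoms: tert-butyl hydroperoxide, CC(C)(C)OO
Why: Ligand exchange places 15 on pentavalent vanadium as its C5 alkoxide beside the bound tert-butylperoxide, and the peroxide oxygen passes to the tethered C2=C3 bond through a chair-like array (V, O, C5, C4, C3 and the oxygen in flight); the closest known reaction type is the hydroxyl-directed vanadium epoxidation of homoallylic alcohols in its ligand-controlled form, followed by the acid-promoted cyclisation of 3,4-epoxy alcohols to oxolan-3-ols. Syn oxygen transfer to the Z-alkene gives the cis-epoxide 16, so C3 is fixed by the face that is attacked. That face is the selectivity the step needs: with the Z substituent holding the far alkene carbon outside the chair, an equatorial C5 side chain would lead to the other face, so the substrate alone is biased against the target; the twofold-symmetric bishydroxamate, whose chiral pocket reaches the alkene through the C5–O–V anchor, is used in the enantiomeric form that overrides this bias. The oxolane is then closed by the same C5 oxygen attacking C2 from the rear of the epoxide C–O bond, a 5-endo-tet opening preferred over 4-exo attack at C3 because the latter would give a strained oxetane; the Lewis acidic metal starts it and catalytic CSA completes it. C2 is set by this inversion alone: inversion at C2 of a cis-epoxide leaves the arylmethyl group and the C3 hydroxyl on one face, so the Z geometry made in step 9 controls the 2,3-cis relation. C5 is not touched. Because the oxidant is delivered only within the alkoxide complex, the electron-rich arenes, the ketone and the benzylic positions are left alone.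

Step 11
Reactants: 17 (2R,3R,5R)-2-(ArCH2)-5-(2-Ar-2-oxoethyl)oxolan-3-ol
Product: 18 renealtin A, (2R,3R,5R)-2-(4-hydroxy-3-methoxybenzyl)-5-[2-(4-hydroxy-3-methoxyphenyl)-2-oxoethyl]oxolan-3-ol
Conditions: TBAF, AcOH, THF, 0 °C
Reagents that add atoms: none
Why: Fluoride cleavage of the two aryl silyl ethers; acetic acid buffers fluoride and phenoxide basicity so that the β-alkoxy ketone does not open by retro-oxa-Michael reaction and C5 keeps its configuration.

## Compound list

1 | vanillin (4-hydroxy-3-methoxybenzaldehyde) | COc1cc(C=O)ccc1O | starting material
2 | 4-[(tert-butyldimethylsilyl)oxy]-3-methoxybenzaldehyde (ArCHO) | COc1cc(C=O)ccc1O[Si](C)(C)C(C)(C)C | intermediate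
3 | 2-Ar-1,3-dithiane | COc1cc(C2SCCCS2)ccc1O[Si](C)(C)C(C)(C)C | intermediate
4 | (S)-epichlorohydrin, (2S)-2-(chloromethyl)oxirane | ClC[C@@H]1CO1 | starting material
5 | 2-lithio-2-Ar-1,3-dithiane (formed in the flask) | COc1cc(C2([Li])SCCCS2)ccc1O[Si](C)(C)C(C)(C)C | intermediate
6 | lithium (2S)-1-chloro-3-(2-Ar-1,3-dithian-2-yl)propan-2-olate (formed in the flask) | COc1cc(C2(C[C@@H](CCl)O[Li])SCCCS2)ccc1O[Si](C)(C)C(C)(C)C | intermediate
7 | (S)-2-Ar-2-(oxiran-2-ylmethyl)-1,3-dithiane | COc1cc(C2(C[C@H]3CO3)SCCCS2)ccc1O[Si](C)(C)C(C)(C)C | intermediate
8 | ArCH2OH, {4-[(tert-butyldimethylsilyl)oxy]-3-methoxyphenyl}methanol | COc1cc(CO)ccc1O[Si](C)(C)C(C)(C)C | intermediate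
9 | ArCH2Br, [4-(bromomethyl)-2-methoxyphenoxy](tert-butyl)dimethylsilane | COc1cc(CBr)ccc1O[Si](C)(C)C(C)(C)C | intermediate
10 | ethynylmagnesium bromide | C#C[Mg]Br | starting material
11 | 3-Ar-prop-1-yne, tert-butyl[2-methoxy-4-(prop-2-yn-1-yl)phenoxy]dimethylsilane | COc1cc(CC#C)ccc1O[Si](C)(C)C(C)(C)C | intermediate
12 | lithium 3-Ar-prop-1-yn-1-ide, the lithium acetylide of 11 (formed in the flask) | COc1cc(CC#C[Li])ccc1O[Si](C)(C)C(C)(C)C | intermediate
13 | (2R)-1-(2-Ar-1,3-dithian-2-yl)-6-Ar-hex-4-yn-2-ol | COc1cc(C2(C[C@H](O)CC#CCc3ccc(O[Si](C)(C)C(C)(C)C)c(OC)c3)SCCCS2)ccc1O[Si](C)(C)C(C)(C)C | intermediate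
14 | (3R)-1,7-di-Ar-3-hydroxyhept-5-yn-1-one | COc1cc(C(=O)C[C@H](O)CC#CCc2ccc(O[Si](C)(C)C(C)(C)C)c(OC)c2)ccc1O[Si](C)(C)C(C)(C)C | intermediate
15 | (3R,5Z)-1,7-di-Ar-3-hydroxyhept-5-en-1-one (C3 of this name is C5 of the ring numbering) | COc1cc(C/C=C\C[C@@H](O)CC(=O)c2ccc(O[Si](C)(C)C(C)(C)C)c(OC)c2)ccc1O[Si](C)(C)C(C)(C)C | intermediate
16 | (3R)-1-Ar-4-[(2R,3S)-3-(ArCH2)oxiran-2-yl]-3-hydroxybutan-1-one, the cis-epoxy alcohol (formed in the flask) | COc1cc(C[C@@H]2O[C@@H]2C[C@@H](O)CC(=O)c3ccc(O[Si](C)(C)C(C)(C)C)c(OC)c3)ccc1O[Si](C)(C)C(C)(C)C | intermediate
17 | (2R,3R,5R)-2-(ArCH2)-5-(2-Ar-2-oxoethyl)oxolan-3-ol, all-cis, bis-TBS ether of renealtin A | COc1cc(C[C@@H]2[C@H](O)C[C@H](CC(=O)c3ccc(O[Si](C)(C)C(C)(C)C)c(OC)c3)O2)ccc1O[Si](C)(C)C(C)(C)C | intermediate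
18 | renealtin A, (2R,3R,5R)-2-(4-hydroxy-3-methoxybenzyl)-5-[2-(4-hydroxy-3-methoxyphenyl)-2-oxoethyl]oxolan-3-ol | COc1cc(C[C@H]2O[C@@H](CC(=O)c3ccc(O)c(OC)c3)C[C@H]2O)ccc1O | target

## Step count and least certain steps

Total step count: 11. Longest linear sequence: 9 steps (1 → 2 → 8 → 9 → 11 → 13 → 14 → 15 → 17 → 18).

**Step 10 (key step).** The most likely failure is poor or reversed facial selectivity in the oxygen transfer, together with slow turnover. Catalyst and substrate form a mismatched pair: the chair that the substrate prefers (C5 side chain equatorial) delivers oxygen to the face that, after the same closure, would put the C5 side chain trans to the C3 hydroxyl. The ligand must therefore win against the substrate. A smaller risk is participation of the electron-rich aryl ring at C2 during the acid-promoted closure, which would erode the stereospecificity; this is why only catalytic CSA is used.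

The fallback sets out from the lithiated dithiane 5 and comes back to the route at 17. It changes the approach: C5 is no longer fixed before the ring is made but corrected afterwards under thermodynamic control.
- 5 is alkylated with (R)-epichlorohydrin F1 instead of 4. Through the lithium chloroalkoxide F2 this gives the (R)-epoxide F3.
- The operations of steps 7, 8 and 9 then give the (S)-alkynol F4, the (S)-hydroxy ketone F5 and the (3S,5Z)-alkenol F6, the enantiomer of 15.
- In F6 the substrate-preferred chair leads to the epoxide configuration that the target needs at C2 and C3, so substrate and catalyst now cooperate. VO(acac)2 with TBHP alone, or the same ligand as a matched pair, should give the cis-epoxy alcohol F7 and, after CSA, the oxolane F8. F8 has C2 and C3 as in 17 and only C5 inverted.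
- F8 is equilibrated with catalytic DBU in toluene through reversible retro-oxa-Michael and oxa-Michael reaction at the β-alkoxy ketone. Compound 17 has both 1,3-related pairs of ring substituents cis and can form a hydrogen bond from the C3 hydroxyl to the ketone, so it is expected to be the favoured C5 epimer. Remaining F8 is separated and resubmitted.

**Step 7.** The most likely failure is deprotonation at the benzylic–propargylic CH2 with propargyl–allenyl isomerisation of the nucleophile, or Lewis-acid-induced opening of the epoxide with participation of a dithiane sulfur. Either would consume 7 without forming the C3–C4 bond.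

The fallback sets out from epoxide 7 and comes back at 13. It makes the benzylic C–C bond last, so that 11 and 12 are not needed.
- 7 is opened with lithium acetylide (from acetylene and n-BuLi) and BF3·OEt2 to the terminal alkynol F9.
- Two equivalents of EtMgBr convert F9 into the bis(bromomagnesium) alkoxide acetylide F10.
- F10 is coupled with benzylic bromide 9 under CuBr·SMe2 catalysis, the reaction type of step 6, to give 13.

**Step 9.** The most likely failure is over-reduction, or migration of the skipped double bond toward conjugation with the arene on the palladium surface. The reaction may also stall through poisoning by sulfur residues carried over from step 8.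

The fallback sets out from 13 and comes back at 15. It uses no metal surface and reduces the alkyne while sulfur is still present.
- Syn-hydroboration of the alkyne of 13 with dicyclohexylborane (the hydroxyl consumes one further equivalent), then protonolysis with acetic acid, gives the Z-alkenyl dithiane F11.
- Alkylative hydrolysis as in step 8 (MeI, CaCO3, aqueous MeCN) then gives 15.

**Step 6.** The most likely failure is base-induced propargyl–allenyl isomerisation and a second benzylation at the acetylenic terminus, because the product is a terminal alkyne with an acidic CH2. Homocoupling of the easily ionised benzylic bromide is also possible.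

The fallback sets out from 9 and comes back at 11. It caps the alkyne terminus during the coupling.
- 9 is coupled under CuBr·SMe2 catalysis with [(trimethylsilyl)ethynyl]magnesium bromide (from ethynyltrimethylsilane and EtMgBr) to give the C-silylated alkyne F12, which has no acetylenic hydrogen.
- AgNO3-catalysed protodesilylation in aqueous acetone then frees 11 without touching the aryl silyl ether.

## Further compounds

F1 | step 10 | (R)-epichlorohydrin, (2R)-2-(chloromethyl)oxirane | ClC[C@H]1CO1
F2 | step 10 | lithium (2R)-1-chloro-3-(2-Ar-1,3-dithian-2-yl)propan-2-olate | COc1cc(C2(C[C@H](CCl)O[Li])SCCCS2)ccc1O[Si](C)(C)C(C)(C)C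
F3 | step 10 | (R)-2-Ar-2-(oxiran-2-ylmethyl)-1,3-dithiane | COc1cc(C2(C[C@@H]3CO3)SCCCS2)ccc1O[Si](C)(C)C(C)(C)C
F4 | step 10 | (2S)-1-(2-Ar-1,3-dithian-2-yl)-6-Ar-hex-4-yn-2-ol | COc1cc(C2(C[C@@H](O)CC#CCc3ccc(O[Si](C)(C)C(C)(C)C)c(OC)c3)SCCCS2)ccc1O[Si](C)(C)C(C)(C)C
F5 | step 10 | (3S)-1,7-di-Ar-3-hydroxyhept-5-yn-1-one | COc1cc(C(=O)C[C@@H](O)CC#CCc2ccc(O[Si](C)(C)C(C)(C)C)c(OC)c2)ccc1O[Si](C)(C)C(C)(C)C
F6 | step 10 | (3S,5Z)-1,7-di-Ar-3-hydroxyhept-5-en-1-one | COc1cc(C/C=C\C[C@H](O)CC(=O)c2ccc(O[Si](C)(C)C(C)(C)C)c(OC)c2)ccc1O[Si](C)(C)C(C)(C)C
F7 | step 10 | (3S)-1-Ar-4-[(2R,3S)-3-(ArCH2)oxiran-2-yl]-3-hydroxybutan-1-one | COc1cc(C[C@@H]2O[C@@H]2C[C@H](O)CC(=O)c3ccc(O[Si](C)(C)C(C)(C)C)c(OC)c3)ccc1O[Si](C)(C)C(C)(C)C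
F8 | step 10 | (2R,3R,5S)-2-(ArCH2)-5-(2-Ar-2-oxoethyl)oxolan-3-ol, the C5 epimer of 17 | COc1cc(C[C@@H]2[C@H](O)C[C@@H](CC(=O)c3ccc(O[Si](C)(C)C(C)(C)C)c(OC)c3)O2)ccc1O[Si](C)(C)C(C)(C)C
F9 | step 7 | (2R)-1-(2-Ar-1,3-dithian-2-yl)pent-4-yn-2-ol | COc1cc(C2(C[C@H](O)CC#C)SCCCS2)ccc1O[Si](C)(C)C(C)(C)C
F10 | step 7 | bis(bromomagnesium) alkoxide acetylide of F9 | COc1cc(C2(C[C@H](O[Mg]Br)CC#C[Mg]Br)SCCCS2)ccc1O[Si](C)(C)C(C)(C)C
F11 | step 9 | (2R,4Z)-1-(2-Ar-1,3-dithian-2-yl)-6-Ar-hex-4-en-2-ol | COc1cc(C2(C[C@H](O)C/C=C\Cc3ccc(O[Si](C)(C)C(C)(C)C)c(OC)c3)SCCCS2)ccc1O[Si](C)(C)C(C)(C)C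
F12 | step 6 | tert-butyl{2-methoxy-4-[3-(trimethylsilyl)prop-2-yn-1-yl]phenoxy}dimethylsilane | COc1cc(CC#C[Si](C)(C)C)ccc1O[Si](C)(C)C(C)(C)C
A1 | alternative 1 | furan | c1ccoc1
A2 | alternative 1 | 1,1,3,3-tetrabromoacetone | O=C(C(Br)Br)C(Br)Br
A3 | alternative 1 | zinc–copper couple | [Zn].[Cu]
A4 | alternative 1 | meso-8-oxabicyclo[3.2.1]oct-6-en-3-one | O=C1C[C@H]2C=C[C@@H](C1)O2
A5 | alternative 2 | (2R,5R)-2-[(2-Ar-1,3-dithian-2-yl)methyl]-5-(ArCH2)-4-methylidene-1,3-dioxolane (cis) | C=C1O[C@H](CC2(c3ccc(O[Si](C)(C)C(C)(C)C)c(OC)c3)SCCCS2)O[C@@H]1Cc1ccc(O[Si](C)(C)C(C)(C)C)c(OC)c1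
A6 | alternative 2 | triisobutylaluminium, iBu3Al | CC(C)C[Al](CC(C)C)CC(C)C
A7 | alternative 2 | (2R,3R,5R)-2-(ArCH2)-5-[(2-Ar-1,3-dithian-2-yl)methyl]oxolan-3-ol (all-cis) | COc1cc(C[C@@H]2[C@H](O)C[C@H](CC3(c4ccc(O[Si](C)(C)C(C)(C)C)c(OC)c4)SCCCS3)O2)ccc1O[Si](C)(C)C(C)(C)C
A8 | alternative 3 | (4R)-5-(2-Ar-1,3-dioxolan-2-yl)-4-(ArCH2O)-1-diazopentan-2-one | [N-]=[N+]=CC(=O)C[C@H](CC1(c2ccc(O[Si](C)(C)C(C)(C)C)c(OC)c2)OCCO1)OCc1ccc(O[Si](C)(C)C(C)(C)C)c(OC)c1
A9 | alternative 3 | copper bis(hexafluoroacetylacetonate), Cu(hfacac)2 | [Cu+2].[O-]C(=CC(=O)C(F)(F)F)C(F)(F)F.[O-]C(=CC(=O)C(F)(F)F)C(F)(F)F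
A10 | alternative 3 | (2R,5R)-2-(ArCH2)-5-[(2-Ar-1,3-dioxolan-2-yl)methyl]oxolan-3-one (cis) | COc1cc(C[C@@H]2C(=O)C[C@H](CC3(c4ccc(O[Si](C)(C)C(C)(C)C)c(OC)c4)OCCO3)O2)ccc1O[Si](C)(C)C(C)(C)C
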